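**Retrosynthetic overview**
1. Asperglaucin A ⇐ its tris-MOM ether by acetal cleavage; the benzene ring is bought in and the fused five-membered thiolactone is the only ring to be made.
2. Feature used: the thiolactone carbonyl carbon C1 is a one-carbon link between aromatic C7a and ring sulfur S2 (bound to benzylic C3). C7a–C1 and C1–S2 are therefore cut together and C1 is supplied as CO ⇒ ortho-iodo benzylic thiol.
3. C3–S ⇐ (1R,2R) benzylic alcohol by Mitsunobu inversion with thioacetic acid; C7a–I ⇐ alkoxide/OMOM-directed ortho-lithiation–iodination.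
4. C3a–C3 ⇐ chelation-controlled addition of an aryl Grignard (from 2,5-dibromohydroquinone and prenyl bromide) to (R)-2-(methoxymethoxy)heptanal (from (R)-benzyl glycidyl ether and butylmagnesium chloride).
5. Order of rings: the arene is carried through; the thiolactone ring is closed in the penultimate step.

Key step: step 11

Assumption: aldehyde 11 is used directly after oxidation because α-alkoxy aldehydes can epimerise on storage; organometallic species made in the flask are numbered as non-isolated intermediates, catalytic-cycle species are not.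

**Step 1**
Reactants: 1 2,5-dibromobenzene-1,4-diol (2,5-dibromohydroquinone)
Product: 2 1,4-dibromo-2,5-bis(methoxymethoxy)benzene
Conditions: NaH, MOMCl, DMF, 0 °C → rt
Reagents that add atoms: chloromethyl methyl ether, COCCl
Why: Williamson-type O-alkylation of the bis-phenoxide with MOMCl should give the bis-acetal, which masks both phenols and supplies the chelating/directing OMOM groups used later.

**Step 2**
Reactants: 2 1,4-dibromo-2,5-bis(methoxymethoxy)benzene; 3 1-bromo-3-methylbut-2-ene (prenyl bromide)
Product: 6 1-bromo-2,5-bis(methoxymethoxy)-4-(3-methylbut-2-en-1-yl)benzene, via aryllithium 4 (not isolated), via arylcopper 5 (not isolated)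
Conditions: n-BuLi (1.0 equiv), THF, −78 °C; CuBr·SMe2; then 3, −78 → 0 °C
Reagents that add atoms: none
Why: Mono bromine–lithium exchange (the second exchange is much slower on the electron-rich aryllithium), transmetalation to copper and SN2 allylation should give the linear prenyl arene, copper suppressing SN2′ attack and halogen scrambling.

**Step 3**
Reactants: 7 (2R)-2-[(benzyloxy)methyl]oxirane ((R)-benzyl glycidyl ether)
Product: 8 (2R)-1-(benzyloxy)heptan-2-ol
Conditions: n-BuMgCl, CuI (10 mol%), THF, −40 → −20 °C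
Reagents that add atoms: butylmagnesium chloride, CCCC[Mg]Cl
Why: Copper-catalysed Grignard opening of the terminal epoxide occurs at the CH2 carbon, so the C–O stereocentre (the future C1′) is not touched and stays R.

**Step 4**
Reactants: 8 (2R)-1-(benzyloxy)heptan-2-ol
Product: 9 (2R)-1-(benzyloxy)-2-(methoxymethoxy)heptane
Conditions: MOMCl, iPr2NEt, Bu4NI (cat.), CH2Cl2, 0 °C → rt
Reagents that add atoms: chloromethyl methyl ether, COCCl
Why: Standard MOM protection (O-alkylation by the oxocarbenium-like chloromethyl ether) installs the chelating group needed for the later carbonyl addition.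

**Step 5**
Reactants: 9 (2R)-1-(benzyloxy)-2-(methoxymethoxy)heptane
Product: 10 (2R)-2-(methoxymethoxy)heptan-1-ol
Conditions: H2 (1 atm), 10% Pd/C, EtOAc, rt
Reagents that add atoms: none
Why: Hydrogenolysis cleaves the benzyl ether selectively, the MOM acetal being inert under neutral hydrogenation.

**Step 6**
Reactants: 10 (2R)-2-(methoxymethoxy)heptan-1-ol
Product: 11 (2R)-2-(methoxymethoxy)heptanal
Conditions: Dess–Martin periodinane, NaHCO3, CH2Cl2, 0 °C → rt; used crude
Reagents that add atoms: none
Why: Dess–Martin oxidation under buffered, non-basic conditions should give the α-alkoxy aldehyde without epimerisation of the α-stereocentre.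

**Step 7**
Reactants: 6 1-bromo-2,5-bis(methoxymethoxy)-4-(3-methylbut-2-en-1-yl)benzene; 11 (2R)-2-(methoxymethoxy)heptanal
Product: 14 (1R,2R)-1-[2,5-bis(methoxymethoxy)-4-(3-methylbut-2-en-1-yl)phenyl]-2-(methoxymethoxy)heptan-1-ol, via aryllithium 12 (not isolated), via arylmagnesium bromide 13 (not isolated)
Conditions: t-BuLi (2 equiv), Et2O, −78 °C; MgBr2·OEt2, −78 → 0 °C; then 11, CH2Cl2/Et2O, −78 °C
Reagents that add atoms: none
Why: Bromine–lithium exchange and transmetalation give the aryl Grignard, which adds to the aldehyde under Cram-chelate control (Mg bridging the carbonyl and α-OMOM oxygens, attack on the face opposite the pentyl chain), setting C1 as R in the 1,2-syn (1R,2R) alcohol.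

**Step 8**
Reactants: 14 (1R,2R)-1-[2,5-bis(methoxymethoxy)-4-(3-methylbut-2-en-1-yl)phenyl]-2-(methoxymethoxy)heptan-1-ol
Product: 16 (1R,2R)-1-[2-iodo-3,6-bis(methoxymethoxy)-4-(3-methylbut-2-en-1-yl)phenyl]-2-(methoxymethoxy)heptan-1-ol, via dilithio alkoxide 15 (not isolated)
Conditions: n-BuLi (2.5 equiv), TMEDA, Et2O, −78 → 0 °C; then I2, THF, −78 °C
Reagents that add atoms: iodine, II
Why: Directed ortho-metalation, in which the lithium alkoxide formed first and the neighbouring ring OMOM together guide the second equivalent of base to the ring C–H between them (the future C7a), followed by iodinolysis of the aryllithium, should give the iodide with both stereocentres untouched.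

**Step 9**
Reactants: 16 (1R,2R)-1-[2-iodo-3,6-bis(methoxymethoxy)-4-(3-methylbut-2-en-1-yl)phenyl]-2-(methoxymethoxy)heptan-1-ol
Product: 17 S-{(1S,2R)-1-[2-iodo-3,6-bis(methoxymethoxy)-4-(3-methylbut-2-en-1-yl)phenyl]-2-(methoxymethoxy)heptyl} ethanethioate
Conditions: PPh3, DIAD, THF, 0 °C; then 16 + AcSH, 0 °C → rt
Reagents that add atoms: thioacetic acid, CC(=O)S
Why: Mitsunobu reaction, in which thioacetate displaces the oxyphosphonium by SN2 with inversion (1R → 1S), the β-OMOM group and the twisted di-ortho-substituted ring disfavouring ionisation of the benzylic C–O bond.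

**Step 10**
Reactants: 17 S-{(1S,2R)-1-[2-iodo-3,6-bis(methoxymethoxy)-4-(3-methylbut-2-en-1-yl)phenyl]-2-(methoxymethoxy)heptyl} ethanethioate
Product: 18 (1S,2R)-1-[2-iodo-3,6-bis(methoxymethoxy)-4-(3-methylbut-2-en-1-yl)phenyl]-2-(methoxymethoxy)heptane-1-thiol
Conditions: K2CO3 (cat.), degassed MeOH, 0 °C, argon; NH4Cl quench; used at once
Reagents that add atoms: none
Why: Base-catalysed methanolysis of the thioester (transesterification to methyl acetate) frees the thiol without touching the C–S stereocentre, and exclusion of oxygen prevents disulfide formation.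

**Step 11**
Reactants: 18 (1S,2R)-1-[2-iodo-3,6-bis(methoxymethoxy)-4-(3-methylbut-2-en-1-yl)phenyl]-2-(methoxymethoxy)heptane-1-thiol
Product: 19 (3S)-4,7-bis(methoxymethoxy)-3-[(1R)-1-(methoxymethoxy)hexyl]-6-(3-methylbut-2-en-1-yl)-2-benzothiophen-1(3H)-one (tris-MOM asperglaucin A)
Conditions: Pd(OAc)2 (5 mol%), Xantphos (6 mol%), Et3N, CO (1 atm), toluene (dilute), 70 °C
Reagents that add atoms: carbon monoxide, [C-]#[O+]
Why: Pd(0) inserts into the C7a–I bond, CO coordinates and migrates to give an aroyl–Pd(II) species, and the benzylic thiolate (formed with Et3N) is acylated at sulfur, by attack on the acyl carbon or by C–S reductive elimination from an acyl(thiolato)palladium, which forms C7a–C1 and C1–S and returns Pd(0). The closest known reactions are the Pd-catalysed thiocarbonylation of aryl iodides with thiols and CO and the carbonylative lactonisation of ortho-halobenzyl alcohols. The thiolactone ring closes in a 5-exo-trig mode at the acyl carbon, its size fixed by the ortho relationship of the iodide and the CH–SH group. No stereocentre is created; C3 and C1′ are not bonded to any reacting atom and triethylamine is too weak a base to remove the C3–H of the product, so (3S,1′R) is carried through. S- over O-acylation is secured by the MOM ether on the C1′ oxygen, and direct C–S coupling is excluded because it would give a four-membered ring, so carbonylation precedes closure. A wide-bite-angle diphosphine, 1 atm CO and dilution are chosen to keep thiolate from saturating palladium and to disfavour intermolecular thioester formation.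

**Step 12**
Reactants: 19 (3S)-4,7-bis(methoxymethoxy)-3-[(1R)-1-(methoxymethoxy)hexyl]-6-(3-methylbut-2-en-1-yl)-2-benzothiophen-1(3H)-one
Product: 20 asperglaucin A, (3S)-4,7-dihydroxy-3-[(1R)-1-hydroxyhexyl]-6-(3-methylbut-2-en-1-yl)-2-benzothiophen-1(3H)-one
Conditions: TMSOTf, 2,2′-bipyridyl, CH2Cl2, 0 °C → rt; then H2O; aq. NaHCO3 work-up
Reagents that add atoms: none
Why: Silyl triflate/bipyridyl acetal cleavage (non-protic MOM deprotection) converts the alkyl MOM ether into an N-(alkoxymethyl)pyridinium salt and the aryl MOM ethers into aryl silyl ethers, all hydrolysed by water, so the ortho-prenyl phenol and the β-hydroxy thiolactone are not exposed to Brønsted acid.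

**Compound list**
1 | 2,5-dibromobenzene-1,4-diol | Oc1cc(Br)c(O)cc1Br | starting material
2 | 1,4-dibromo-2,5-bis(methoxymethoxy)benzene | COCOc1cc(Br)c(OCOC)cc1Br | intermediate
3 | 1-bromo-3-methylbut-2-ene (prenyl bromide) | CC(C)=CCBr | starting material
4 | [4-bromo-2,5-bis(methoxymethoxy)phenyl]lithium | [Li]c1cc(OCOC)c(Br)cc1OCOC | intermediate
5 | [4-bromo-2,5-bis(methoxymethoxy)phenyl]copper | [Cu]c1cc(OCOC)c(Br)cc1OCOC | intermediate
6 | 1-bromo-2,5-bis(methoxymethoxy)-4-(3-methylbut-2-en-1-yl)benzene | Brc1cc(OCOC)c(CC=C(C)C)cc1OCOC | intermediate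
7 | (2R)-2-[(benzyloxy)methyl]oxirane | c1ccccc1COC[C@H]1CO1 | starting material
8 | (2R)-1-(benzyloxy)heptan-2-ol | CCCCC[C@@H](O)COCc1ccccc1 | intermediate
9 | (2R)-1-(benzyloxy)-2-(methoxymethoxy)heptane | CCCCC[C@@H](OCOC)COCc1ccccc1 | intermediate
10 | (2R)-2-(methoxymethoxy)heptan-1-ol | CCCCC[C@@H](OCOC)CO | intermediate
11 | (2R)-2-(methoxymethoxy)heptanal | CCCCC[C@@H](OCOC)C=O | intermediate
12 | [2,5-bis(methoxymethoxy)-4-(3-methylbut-2-en-1-yl)phenyl]lithium | [Li]c1cc(OCOC)c(CC=C(C)C)cc1OCOC | intermediate
13 | [2,5-bis(methoxymethoxy)-4-(3-methylbut-2-en-1-yl)phenyl]magnesium bromide | Br[Mg]c1cc(OCOC)c(CC=C(C)C)cc1OCOC | intermediate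
14 | (1R,2R)-1-[2,5-bis(methoxymethoxy)-4-(3-methylbut-2-en-1-yl)phenyl]-2-(methoxymethoxy)heptan-1-ol | CCCCC[C@@H](OCOC)[C@H](O)c1cc(OCOC)c(CC=C(C)C)cc1OCOC | intermediate
15 | lithium (1R,2R)-1-[2-lithio-3,6-bis(methoxymethoxy)-4-(3-methylbut-2-en-1-yl)phenyl]-2-(methoxymethoxy)heptan-1-olate | CCCCC[C@@H](OCOC)[C@H](O[Li])c1c([Li])c(OCOC)c(CC=C(C)C)cc1OCOC | intermediate
16 | (1R,2R)-1-[2-iodo-3,6-bis(methoxymethoxy)-4-(3-methylbut-2-en-1-yl)phenyl]-2-(methoxymethoxy)heptan-1-ol | CCCCC[C@@H](OCOC)[C@H](O)c1c(I)c(OCOC)c(CC=C(C)C)cc1OCOC | intermediate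
17 | S-{(1S,2R)-1-[2-iodo-3,6-bis(methoxymethoxy)-4-(3-methylbut-2-en-1-yl)phenyl]-2-(methoxymethoxy)heptyl} ethanethioate | CCCCC[C@@H](OCOC)[C@@H](SC(C)=O)c1c(I)c(OCOC)c(CC=C(C)C)cc1OCOC | intermediate
18 | (1S,2R)-1-[2-iodo-3,6-bis(methoxymethoxy)-4-(3-methylbut-2-en-1-yl)phenyl]-2-(methoxymethoxy)heptane-1-thiol | CCCCC[C@@H](OCOC)[C@@H](S)c1c(I)c(OCOC)c(CC=C(C)C)cc1OCOC | intermediate
19 | (3S)-4,7-bis(methoxymethoxy)-3-[(1R)-1-(methoxymethoxy)hexyl]-6-(3-methylbut-2-en-1-yl)-2-benzothiophen-1(3H)-one | CCCCC[C@@H](OCOC)[C@H]1SC(=O)c2c(OCOC)c(CC=C(C)C)cc(OCOC)c21 | intermediate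
20 | asperglaucin A | CCCCC[C@@H](O)[C@H]1SC(=O)c2c(O)c(CC=C(C)C)cc(O)c21 | target

**Step count**
Total: 12 steps. Longest linear sequence: 10 steps (7 → 20, steps 3–12).

**Steps most likely to fail**

Step 9 (Mitsunobu thioacetylation). Backside attack at the benzylic carbon is hindered by the ortho iodine, the ortho OMOM group and the branched C2. The oxyphosphonium may therefore be consumed by ionisation or elimination faster than by SN2, giving incomplete conversion or erosion of the inversion. The fallback separates activation from substitution and sets out from alcohol 16. Methanesulfonic anhydride and Et3N in CH2Cl2 at −20 °C (chloride-free, small leaving group) should give (1R,2R)-1-[2-iodo-3,6-bis(methoxymethoxy)-4-(3-methylbut-2-en-1-yl)phenyl]-2-(methoxymethoxy)heptyl methanesulfonate F1. Displacement with cesium thioacetate in DMF at room temperature, by an unencumbered thiocarboxylate, should then give the inverted thioester and come back to the route at 17.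

Step 11 (carbonylative ring closure). Binding of the thiolate to palladium, oxidative dimerisation of the thiol or reduction of the C–I bond may outrun CO insertion and acyl transfer. The fallback builds the same two bonds without palladium and sets out from thiol 18. i-PrMgCl·LiCl (2.2 equiv) in THF at −40 °C should deprotonate the thiol and effect iodine–magnesium exchange, giving chloromagnesium (1S,2R)-1-[2-(chloromagnesio)-3,6-bis(methoxymethoxy)-4-(3-methylbut-2-en-1-yl)phenyl]-2-(methoxymethoxy)heptane-1-thiolate F2. Carboxylation with CO2 and acidic work-up should give 2-[(1S,2R)-2-(methoxymethoxy)-1-sulfanylheptyl]-3,6-bis(methoxymethoxy)-5-(3-methylbut-2-en-1-yl)benzoic acid F3. Dehydrative thiolactonisation with EDC·HCl and DMAP in CH2Cl2 comes back to the route at 19.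

Step 8 (ortho-lithiation–iodination). Deprotonation at the benzylic/allylic CH2 of the prenyl group or at C5 may compete with metalation between the alkoxide-bearing carbon and OMOM, leading to iodination at the wrong site. The fallback puts the halogen in place before the C–C bond is made; it sets out from aldehyde 11 and prenyl bromide 3, with commercial 2,6-dibromohydroquinone (Oc1cc(Br)c(O)c(Br)c1) as the arene source.
- Bis-MOM protection as in step 1 should give 1,3-dibromo-2,5-bis(methoxymethoxy)benzene F4.
- Mono bromine–lithium exchange and copper-mediated prenylation with 3, as in step 2, should give 1-bromo-2,5-bis(methoxymethoxy)-3-(3-methylbut-2-en-1-yl)benzene F5.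
- LiTMP in THF at −78 °C removes the acidic ring proton between bromine and OMOM (an amide base does not touch the prenyl CH2), giving [2-bromo-3,6-bis(methoxymethoxy)-4-(3-methylbut-2-en-1-yl)phenyl]lithium F6.
- Transmetalation with MgBr2·OEt2 gives [2-bromo-3,6-bis(methoxymethoxy)-4-(3-methylbut-2-en-1-yl)phenyl]magnesium bromide F7.
- Chelation-controlled addition to 11 at −78 °C should give (1R,2R)-1-[2-bromo-3,6-bis(methoxymethoxy)-4-(3-methylbut-2-en-1-yl)phenyl]-2-(methoxymethoxy)heptan-1-ol F8.
- Copper-catalysed aromatic Finkelstein exchange (CuI, trans-N,N′-dimethylcyclohexane-1,2-diamine, NaI, dioxane, 110 °C) comes back to the route at 16.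

**Further compounds**
F1 | step 9 | (1R,2R)-1-[2-iodo-3,6-bis(methoxymethoxy)-4-(3-methylbut-2-en-1-yl)phenyl]-2-(methoxymethoxy)heptyl methanesulfonate | CCCCC[C@@H](OCOC)[C@H](OS(C)(=O)=O)c1c(I)c(OCOC)c(CC=C(C)C)cc1OCOC
F2 | step 11 | chloromagnesium (1S,2R)-1-[2-(chloromagnesio)-3,6-bis(methoxymethoxy)-4-(3-methylbut-2-en-1-yl)phenyl]-2-(methoxymethoxy)heptane-1-thiolate | CCCCC[C@@H](OCOC)[C@@H](S[Mg]Cl)c1c([Mg]Cl)c(OCOC)c(CC=C(C)C)cc1OCOC
F3 | step 11 | 2-[(1S,2R)-2-(methoxymethoxy)-1-sulfanylheptyl]-3,6-bis(methoxymethoxy)-5-(3-methylbut-2-en-1-yl)benzoic acid | CCCCC[C@@H](OCOC)[C@@H](S)c1c(C(=O)O)c(OCOC)c(CC=C(C)C)cc1OCOC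
F4 | step 8 | 1,3-dibromo-2,5-bis(methoxymethoxy)benzene | COCOc1cc(Br)c(OCOC)c(Br)c1
F5 | step 8 | 1-bromo-2,5-bis(methoxymethoxy)-3-(3-methylbut-2-en-1-yl)benzene | COCOc1cc(Br)c(OCOC)c(CC=C(C)C)c1
F6 | step 8 | [2-bromo-3,6-bis(methoxymethoxy)-4-(3-methylbut-2-en-1-yl)phenyl]lithium | [Li]c1c(Br)c(OCOC)c(CC=C(C)C)cc1OCOC
F7 | step 8 | [2-bromo-3,6-bis(methoxymethoxy)-4-(3-methylbut-2-en-1-yl)phenyl]magnesium bromide | Br[Mg]c1c(Br)c(OCOC)c(CC=C(C)C)cc1OCOC
F8 | step 8 | (1R,2R)-1-[2-bromo-3,6-bis(methoxymethoxy)-4-(3-methylbut-2-en-1-yl)phenyl]-2-(methoxymethoxy)heptan-1-ol | CCCCC[C@@H](OCOC)[C@H](O)c1c(Br)c(OCOC)c(CC=C(C)C)cc1OCOC
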